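No skeletal bond is disconnected: the C5 carbinol is traced back to a carbonyl, so that the target becomes the mono-reduced form of an unsymmetrical 1,7-diarylheptane-3,5-dione. The feature exploited is that C3 and C5 are both carbonyl-level carbons whose arylethyl arms differ only in the aryl ring, guaiacyl ring A on C7 against syringyl ring B on C1. In one operation a ketoreductase reduces the C5 carbonyl alone, on its Si face, creating the C5–H bond and the 5R centre without protecting groups. Its precursor, the free bis-phenolic diketone, comes from acetylacetone, vanillin and syringaldehyde by two boron-templated condensations and one hydrogenation.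

Key step: step 4

Assumption: the β-diketones are drawn as diketo tautomers although they are largely enolised; the borate chelates formed with B2O3/B(OBu)3, which are mixtures of oligomeric borates, are each drawn as the simplest defined member, the dibutoxyboron diketonate (a 2,2-dibutoxy-1,3,2-dioxaborinine), and the difluoroboron chelates are drawn in the same zwitterionic form.

Step 1
Reactants: 1 acetylacetone (pentane-2,4-dione); 2 vanillin (4-hydroxy-3-methoxybenzaldehyde)
Product: 5 feruloylacetone [(E)-6-(4-hydroxy-3-methoxyphenyl)hex-5-ene-2,4-dione], via acetylacetone dibutoxyboron chelate 3 (not isolated), via feruloylacetone dibutoxyboron chelate 4 (not isolated)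
Conditions: 1 (3 equiv), B2O3, B(OBu)3, EtOAc, 70 °C; then 2 (1 equiv), n-BuNH2 (0.2 equiv, added slowly), 70 °C; then 0.5 M aq. HCl, 60 °C
Reagents that add atoms: none
Why: In this boron-templated aldol (Claisen–Schmidt type) condensation the borate chelate masks the central methylene of the diketone and makes a terminal methyl group the nucleophile toward the butyliminium form of the aldehyde, the threefold excess of 1 should hold the reaction at the mono-styryl stage, and acid hydrolysis of the chelate releases the E alkene as the thermodynamic elimination product.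

Step 2
Reactants: 5 feruloylacetone; 6 syringaldehyde (4-hydroxy-3,5-dimethoxybenzaldehyde)
Product: 9 (1E,6E)-1-(4-hydroxy-3,5-dimethoxyphenyl)-7-(4-hydroxy-3-methoxyphenyl)hepta-1,6-diene-3,5-dione, via feruloylacetone difluoroboron chelate 7 (not isolated), via curcuminoid difluoroboron chelate 8 (not isolated)
Conditions: BF3·OEt2 (1.2 equiv), CH2Cl2, rt; water wash, concentration, crude 7 used directly; then 6 (1.1 equiv), n-BuNH2 (0.2 equiv), 4 Å MS, toluene/EtOAc (1:1), 60 °C; then MeOH/H2O (4:1), 1 M aq. NaOH to pH 6, 65 °C
Reagents that add atoms: none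
Why: BF3·OEt2 converts 5 into its difluoroboron chelate, a single defined dioxaborinine that blocks the central carbon and acidifies the one remaining methyl group, so the amine-mediated aldol (Claisen–Schmidt type) condensation with 6 can occur only there and at a temperature low enough to limit retro-aldol exchange of the aryl arms, and hydrolysis of the chelate in aqueous methanol near pH 6 should release the E,E-curcuminoid.

Step 3
Reactants: 9 the unsymmetrical curcuminoid
Product: 10 the saturated diketone 1-(4-hydroxy-3,5-dimethoxyphenyl)-7-(4-hydroxy-3-methoxyphenyl)heptane-3,5-dione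
Conditions: H2 (1 atm), 10% Pd/C, EtOAc/MeOH, rt, stopped after uptake of 2 equiv of H2; recrystallisation
Reagents that add atoms: none
Why: In this heterogeneous catalytic hydrogenation the two conjugated C=C bonds should take up hydrogen on palladium far faster than the enolised 1,3-diketone or the electron-rich arenes, and recrystallisation of 10 keeps any over-reduced racemic alcohol out of the enzymatic step.

Step 4
Reactants: 10 the saturated diketone
Product: 11 (R)-5-hydroxy-1-(4-hydroxy-3,5-dimethoxyphenyl)-7-(4-hydroxy-3-methoxyphenyl)heptan-3-one (CNP0252358.1)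
Conditions: ketoreductase (NADPH-dependent, picked from a screening panel), NADP+ (cat.), glucose dehydrogenase, D-glucose (1.1 equiv), 0.1 M KH2PO4/K2HPO4 buffer pH 6.5, DMSO (10% v/v), 30 °C, N2; EtOAc extraction, SiO2 chromatography
Reagents that add atoms: none
Why: The diketo tautomer of 10, in fast equilibrium with the enol, is bound by the ketoreductase, NADPH transfers a hydride to the Si face of the C5 carbonyl (CIP order O > C4 > C6) while the active-site tyrosine protonates the oxygen, and glucose dehydrogenase regenerates NADPH at the expense of D-glucose. The closest known reaction type is the ketoreductase (alcohol dehydrogenase) mono-reduction of acyclic 1,3-diketones to β-hydroxy ketones, so the reaction type is established and only this pair of arms is untested. No ring is closed and no skeletal bond is formed. The one new stereocentre, C5, is set as R by the enzyme, whose fixed binding mode exposes only the Si face of the bound carbonyl to the nicotinamide hydride. The step needs C5 over C3 regioselectivity, Si-face selectivity and a stop at mono-reduction; the only handle for the first is the difference between ring A (one methoxy group beside the phenol) and ring B (two), which a protein pocket can read where a small reagent cannot, and for this reason the phenols are left free and the enzyme is chosen by screening panels of both facial preferences, read out by chiral HPLC. Over-reduction should be held back by the limiting amount of D-glucose and by the lower reactivity of the unactivated C3 ketone of 11, and the near-neutral buffer should leave the β-hydroxy ketone free of elimination and retro-aldol cleavage.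

Compound list
1 | acetylacetone (pentane-2,4-dione) | CC(=O)CC(C)=O | starting material
2 | vanillin (4-hydroxy-3-methoxybenzaldehyde) | COc1cc(C=O)ccc1O | starting material
3 | acetylacetone dibutoxyboron chelate (2,2-dibutoxy-4,6-dimethyl-1,3,2-dioxaborinine, drawn as the zwitterion; formed in the flask) | CCCCO[B-]1(OCCCC)OC(C)=CC(C)=[O+]1 | intermediate
4 | feruloylacetone dibutoxyboron chelate (formed in the flask) | CCCCO[B-]1(OCCCC)OC(C)=CC(/C=C/c2ccc(O)c(OC)c2)=[O+]1 | intermediate
5 | feruloylacetone, (E)-6-(4-hydroxy-3-methoxyphenyl)hex-5-ene-2,4-dione | CC(=O)CC(=O)/C=C/c1ccc(O)c(OC)c1 | intermediate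
6 | syringaldehyde (4-hydroxy-3,5-dimethoxybenzaldehyde) | COc1cc(C=O)cc(OC)c1O | starting material
7 | feruloylacetone difluoroboron chelate [(E)-2,2-difluoro-4-(4-hydroxy-3-methoxystyryl)-6-methyl-1,3,2-dioxaborinine, drawn as the zwitterion; formed in the flask] | F[B-]1(F)OC(C)=CC(/C=C/c2ccc(O)c(OC)c2)=[O+]1 | intermediate
8 | curcuminoid difluoroboron chelate (difluoroboron chelate of 9; formed in the flask) | F[B-]1(F)OC(/C=C/c2cc(OC)c(O)c(OC)c2)=CC(/C=C/c2ccc(O)c(OC)c2)=[O+]1 | intermediate
9 | (1E,6E)-1-(4-hydroxy-3,5-dimethoxyphenyl)-7-(4-hydroxy-3-methoxyphenyl)hepta-1,6-diene-3,5-dione | COc1cc(/C=C/C(=O)CC(=O)/C=C/c2cc(OC)c(O)c(OC)c2)ccc1O | intermediate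
10 | 1-(4-hydroxy-3,5-dimethoxyphenyl)-7-(4-hydroxy-3-methoxyphenyl)heptane-3,5-dione | COc1cc(CCC(=O)CC(=O)CCc2cc(OC)c(O)c(OC)c2)ccc1O | intermediate
11 | (R)-5-hydroxy-1-(4-hydroxy-3,5-dimethoxyphenyl)-7-(4-hydroxy-3-methoxyphenyl)heptan-3-one | COc1cc(CC[C@@H](O)CC(=O)CCc2cc(OC)c(O)c(OC)c2)ccc1O | target

Total step count: 4. Longest linear sequence: 4 steps (1 → 5 → 9 → 10 → 11).

Steps most likely to fail

Step 4. The enzyme may fail to tell the two carbonyl groups apart, so that hydride goes to C3 as well as C5, or a second reduction may lead on to the diol. The fallback fixes the regiochemistry by construction through an aldol bond formation instead of a reduction; it sets out from 6 and 2 and returns at 11. Syringaldehyde 6 is condensed with acetone (aq. NaOH, acetone as solvent, Claisen–Schmidt) to (E)-4-(4-hydroxy-3,5-dimethoxyphenyl)but-3-en-2-one F1, hydrogenated (H2, Pd/C, EtOAc) to 4-(4-hydroxy-3,5-dimethoxyphenyl)butan-2-one F2 and silylated (TBSCl, imidazole, DMF) to 4-[4-(tert-butyldimethylsilyloxy)-3,5-dimethoxyphenyl]butan-2-one F3. Vanillin 2 is silylated in the same way to 4-(tert-butyldimethylsilyloxy)-3-methoxybenzaldehyde F4, extended with Ph3P=CHCHO (Wittig, toluene, 80 °C) to (E)-3-[4-(tert-butyldimethylsilyloxy)-3-methoxyphenyl]prop-2-enal F5 and hydrogenated at the C=C bond (H2, Pd/C, EtOAc) to 3-[4-(tert-butyldimethylsilyloxy)-3-methoxyphenyl]propanal F6. Kinetic enolisation of F3 on its methyl side (LiN(iPr)2, TMSCl, THF, −78 °C) gives 4-[4-(tert-butyldimethylsilyloxy)-3,5-dimethoxyphenyl]-2-(trimethylsilyloxy)but-1-ene F7. A catalytic asymmetric Mukaiyama aldol addition of F7 to F6 follows (oxazaborolidinone Lewis acid from N-tosyltryptophan and BuB(OH)2, 20 mol %, EtCN, −78 °C, using the tryptophan antipode that directs the enol ether to the Si face of the aldehyde). It should give (R)-1-[4-(tert-butyldimethylsilyloxy)-3,5-dimethoxyphenyl]-7-[4-(tert-butyldimethylsilyloxy)-3-methoxyphenyl]-5-(trimethylsilyloxy)heptan-3-one F8. Global desilylation (Bu4NF, AcOH, THF, 0 °C) then gives 11. Any shortfall in enantiomeric purity would be made up by preparative HPLC on a chiral stationary phase.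

Step 1. Control over the degree of condensation may be lost, so that the mono-styryl chelate reacts with a second vanillin and symmetrical curcumin accompanies the product. The fallback forms the acetyl–methylene bond of the diketone instead of the styryl bond, so that one-to-one stoichiometry is built in; it sets out from 2 and returns at 5. Vanillin 2 is condensed with acetone (aq. NaOH, acetone as solvent, Claisen–Schmidt) to dehydrozingerone [(E)-4-(4-hydroxy-3-methoxyphenyl)but-3-en-2-one] F9 and protected (MOMCl, iPr2NEt, CH2Cl2) as (E)-4-[3-methoxy-4-(methoxymethoxy)phenyl]but-3-en-2-one F10. Crossed Claisen condensation with ethyl acetate (NaH, THF, reflux) acetylates the methyl ketone to (E)-6-[3-methoxy-4-(methoxymethoxy)phenyl]hex-5-ene-2,4-dione F11, and HCl in MeOH at 40 °C removes the acetal to give 5.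

Step 2. The amine and heat may reverse the first condensation, so that the aryl arms are exchanged and the two symmetrical curcuminoids form, which would be hard to separate from 9; release of the diketone from the difluoroboron chelate may also be sluggish. The fallback saturates the vanillin-derived arm before the second condensation, so that it can no longer be exchanged, and uses the readily hydrolysed alkoxyborate template; it sets out from 5 and returns at 10. Hydrogenation of 5 (H2, Pd/C, EtOAc) should give 6-(4-hydroxy-3-methoxyphenyl)hexane-2,4-dione F12. With B2O3 and B(OBu)3 in EtOAc at 70 °C this forms the saturated diketone dibutoxyboron chelate F13, which condenses with 6 (n-BuNH2, 70 °C) at its methyl group, the usual site for borate chelates of alkane-2,4-diones, to the styryl diketone dibutoxyboron chelate F14. Hydrolysis with 0.5 M aq. HCl releases (E)-1-(4-hydroxy-3,5-dimethoxyphenyl)-7-(4-hydroxy-3-methoxyphenyl)hept-1-ene-3,5-dione F15, and hydrogenation of its single C=C bond (H2, Pd/C, EtOAc) gives 10.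

Further compounds
F1 | step 4 | (E)-4-(4-hydroxy-3,5-dimethoxyphenyl)but-3-en-2-one | CC(=O)/C=C/c1cc(OC)c(O)c(OC)c1
F2 | step 4 | 4-(4-hydroxy-3,5-dimethoxyphenyl)butan-2-one | CC(=O)CCc1cc(OC)c(O)c(OC)c1
F3 | step 4 | 4-[4-(tert-butyldimethylsilyloxy)-3,5-dimethoxyphenyl]butan-2-one | CC(=O)CCc1cc(OC)c(O[Si](C)(C)C(C)(C)C)c(OC)c1
F4 | step 4 | 4-(tert-butyldimethylsilyloxy)-3-methoxybenzaldehyde | COc1cc(C=O)ccc1O[Si](C)(C)C(C)(C)C
F5 | step 4 | (E)-3-[4-(tert-butyldimethylsilyloxy)-3-methoxyphenyl]prop-2-enal | COc1cc(/C=C/C=O)ccc1O[Si](C)(C)C(C)(C)C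
F6 | step 4 | 3-[4-(tert-butyldimethylsilyloxy)-3-methoxyphenyl]propanal | COc1cc(CCC=O)ccc1O[Si](C)(C)C(C)(C)C
F7 | step 4 | 4-[4-(tert-butyldimethylsilyloxy)-3,5-dimethoxyphenyl]-2-(trimethylsilyloxy)but-1-ene | C=C(O[Si](C)(C)C)CCc1cc(OC)c(O[Si](C)(C)C(C)(C)C)c(OC)c1
F8 | step 4 | (R)-1-[4-(tert-butyldimethylsilyloxy)-3,5-dimethoxyphenyl]-7-[4-(tert-butyldimethylsilyloxy)-3-methoxyphenyl]-5-(trimethylsilyloxy)heptan-3-one | COc1cc(CC[C@@H](O[Si](C)(C)C)CC(=O)CCc2cc(OC)c(O[Si](C)(C)C(C)(C)C)c(OC)c2)ccc1O[Si](C)(C)C(C)(C)C
F9 | step 1 | dehydrozingerone, (E)-4-(4-hydroxy-3-methoxyphenyl)but-3-en-2-one | CC(=O)/C=C/c1ccc(O)c(OC)c1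
F10 | step 1 | (E)-4-[3-methoxy-4-(methoxymethoxy)phenyl]but-3-en-2-one | CC(=O)/C=C/c1ccc(OCOC)c(OC)c1
F11 | step 1 | (E)-6-[3-methoxy-4-(methoxymethoxy)phenyl]hex-5-ene-2,4-dione | CC(=O)CC(=O)/C=C/c1ccc(OCOC)c(OC)c1
F12 | step 2 | 6-(4-hydroxy-3-methoxyphenyl)hexane-2,4-dione | CC(=O)CC(=O)CCc1ccc(O)c(OC)c1
F13 | step 2 | saturated diketone dibutoxyboron chelate (chelate of F12) | CCCCO[B-]1(OCCCC)OC(C)=CC(CCc2ccc(O)c(OC)c2)=[O+]1
F14 | step 2 | styryl diketone dibutoxyboron chelate (chelate of F15) | CCCCO[B-]1(OCCCC)OC(/C=C/c2cc(OC)c(O)c(OC)c2)=CC(CCc2ccc(O)c(OC)c2)=[O+]1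
F15 | step 2 | (E)-1-(4-hydroxy-3,5-dimethoxyphenyl)-7-(4-hydroxy-3-methoxyphenyl)hept-1-ene-3,5-dione | COc1cc(CCC(=O)CC(=O)/C=C/c2cc(OC)c(O)c(OC)c2)ccc1O
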